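The rate constants come from no measurement; no experiment stands behind them.

A recipe cannot separate Friday's from Sunday's: both get the same charges and the same feed of D, and they differ in the time of reading, 10 d against 3.0 d.

| setting | Friday's | Sunday's |
|---|---|---|
| D | 1.0 M (fed, over 2.5 d) | 1.0 M (fed, over 2.5 d) |
| Q | 1.4 mol% | 1.4 mol% |
| time | 10 d | 3.0 d |
| remark | the fed solution adds 0.25 times the starting volume | the fed solution adds 0.25 times the starting volume |

1. which of the two ends with the longer chains by the average number of monomer units in a chain (chains begun, living or dead) ("neither" if they lie within 10 %) (Friday's / Sunday's / neither)
2. average number of monomer units in a chain (chains begun, living or dead) at the end, Friday's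
3. average number of monomer units in a chain (chains begun, living or dead) at the end, Sunday's

- charges are per starting volume, the dose included; the dosed solution carries all of it
- the average divides the monomer in chains by the number of chains begun, living and dead together
- run time (Friday's): 10 d

    D + Q → L + G (k1 = 2.3 × 10⁻⁴ M⁻¹ min⁻¹)
    D + L → G + L, rate k2*[L]*[D] (k2 = 0.031 M⁻¹ min⁻¹)
    L → X (k3 = 1.4 × 10⁻⁴ min⁻¹)

One chemist divides the charged D by the charged Q, gets 71.4 units a chain for both flasks, and answers neither.

I take the other side, that the reading time matters. Starting and growing both consume D, so cD cancels in the ratio of their rates. The constant of growth over the constant of starting is 135, and this number times cL/cQ gives the units added by growth per chain begun at that moment, which I call the marginal length; I leave out the one unit each start brings itself. The average rises while the marginal length stands above it.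

For Sunday's, the whole charge of D in the final volume would be 0.800 M; I take cD as half of that during the feed, and as that figure afterwards. The logarithm of the fall in Q is then 0.464, so 37.1 % of Q has gone. In a first round no chain dies, and adding up the marginal lengths gives an average of 33.7.

In a second round, L has a half-life of 3.4 d. Giving the chains a mean age of a third of the run leaves 81.7 % alive. Sunday's average becomes 27.5, with a marginal length of 65.0. Since the marginal length is larger than the average, Sunday's is still rising when read, and Friday's is the same flask left longer. I commit to Friday's and give no number for it.

The forecast says Friday's, with 68 and 29, from balances it says it “stepped the mole balances by hand”. Its Sunday figure is a little above mine.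

The simulation gives Friday's, with 68.5 and 29.1. The charge ratio has its region late on: Sunday's left to 30.0 d stands at 70.7, and Friday's left to 100 d at 66.4. Friday's at 10.0 d has a marginal length of 125, above its average. The neighbouring flask is Friday's with 1.7 M of D and the Q loading held. Its cL of 0.00387 M and 21.6 % of its Q left give a marginal length of 127 at 10.0 d, against an average of 82.7.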